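**Retrosynthetic overview** (germacrane numbering C1–C15; rings formed in the order carbocycle → lactone → furanone)
1. 23 ⇐ 21: the 3(2H)-furanone is closed last, across the ten-membered ring, by attack of C10–OH on C3 of a cyclodec-4-en-2-yn-1-one; then the C15 silyl ether is removed.
2. 21 ⇐ 18: the ten-membered carbocycle is closed at C6–C7 (the bond the germacrene cyclase makes) by Cr(II) allylation on a fully oxidised acyclic chain that already carries the C8 crotonate; the 6,12-lactone closes in the same flask.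
3. 18 ⇐ 11 + 16: C1–C2 by acetylide addition; one oxidation then sets the C1 ketone and the C6 aldehyde.
4. 11 ⇐ (R)-linalool: the terpene supplies C1, C7–C10, C14 and the C10 stereocentre; C8–O comes from an organocatalytic α-acyloxylation, C11–C13 from an HWE reagent.
5. 16 ⇐ but-2-yne-1,4-diol: C3–C6 and C15, with the cis C4=C5 geometry set by Red-Al/I2, then Sonogashira coupling.

Assumption: the target SMILES is read as (6S,7S,8R,10R), C3 and C6 cis on C4=C5, (E)-crotonate.
Assumption: commercial (R)-(−)-linalool is taken at ≥97% ee.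

**Route**

Step 1
Reactants: 1 (R)-(−)-linalool
Product: 2 (3R)-3,7-dimethyl-3-[(trimethylsilyl)oxy]octa-1,6-diene
Conditions: 1-(trimethylsilyl)imidazole, CH2Cl2, rt
Reagents that add atoms: 1-(trimethylsilyl)imidazole, C[Si](C)(C)n1ccnc1
Why: O-silylation of the hindered tertiary allylic alcohol masks C10–O until the macrocycle exists; the C10 stereocentre is taken unchanged from the chiral pool.

Step 2
Reactants: 2 (3R)-3,7-dimethyl-3-[(trimethylsilyl)oxy]octa-1,6-diene
Product: 3 (2R)-2-methyl-2-[(trimethylsilyl)oxy]pentanedial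
Conditions: O3, CH2Cl2, −78 °C; then Me2S, −78 °C to rt
Reagents that add atoms: ozone, [O-][O+]=O
Why: Ozonolysis with reductive work-up cleaves both alkenes, giving the C7 aldehyde and the neopentyl C1 aldehyde (no α-hydrogen), whose difference in hindrance lets the next steps act at C7/C8 only.

Step 3
Reactants: 4 (E)-but-2-enoyl chloride
Product: 6 bis[(E)-but-2-enoyl] peroxide, via (E)-but-2-eneperoxoic acid 5 (not isolated)
Conditions: 4 (1.0 equiv in all), 30% aq. H2O2 (0.5 equiv), 2 M NaOH (1.0 equiv), Et2O/H2O, 0 °C; used as a titrated Et2O solution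
Reagents that add atoms: hydrogen peroxide, OO; (E)-but-2-enoyl chloride (second molecule of 4), C/C=C/C(=O)Cl
Why: Schotten–Baumann acylation of alkaline hydrogen peroxide: one molecule of 4 gives the peroxycarboxylate 5, which a second molecule of 4 acylates on its terminal oxygen to the diacyl peroxide, the way dibenzoyl peroxide is made; the peroxide is never concentrated to dryness.

Step 4
Reactants: 7 triethyl phosphonoacetate
Product: 8 ethyl 2-(diethoxyphosphoryl)-3-hydroxypropanoate (racemic)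
Conditions: (CH2O)n (1.0 equiv), piperidine (10 mol %), MeOH, reflux
Reagents that add atoms: formaldehyde (as paraformaldehyde), C=O
Why: Amine-catalysed hydroxymethylation (aldol-type addition of the phosphonate carbanion to formaldehyde) stops at the mono-adduct because olefination would need stoichiometric base, giving the known type of reagent for 2-(hydroxymethyl)alk-2-enoates.

Step 5
Reactants: 3 (2R)-2-methyl-2-[(trimethylsilyl)oxy]pentanedial; 6 bis[(E)-but-2-enoyl] peroxide; 8 ethyl 2-(diethoxyphosphoryl)-3-hydroxypropanoate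
Product: 10 ethyl (2E,4R,6R)-4-{[(E)-but-2-enoyl]oxy}-2-(hydroxymethyl)-6-methyl-7-oxo-6-[(trimethylsilyl)oxy]hept-2-enoate, via α-crotonyloxy dialdehyde 9 (not isolated)
Conditions: (R)-α,α-diphenylprolinol TMS ether (10 mol %), hydroquinone (10 mol %), THF, 0 °C; then 8, K2CO3, H2O, 0 °C
Reagents that add atoms: none
Why: Proposed new method: the enamine of the unhindered C7 aldehyde attacks the O–O bond of 6, exactly as in the known pyrrolidine-catalysed α-benzoyloxylation of aldehydes with dibenzoyl peroxide (closest known reaction) but with a different diacyl peroxide, the (R)-catalyst shielding one enamine face so that oxygen enters to give (R)-C8; the labile α-acyloxy aldehyde is trapped at once by Horner–Wadsworth–Emmons olefination, which is E-selective (C8 trans to CO2Et) and leaves the neopentyl C1 aldehyde alone.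

Step 6
Reactants: 10 ethyl (2E,4R,6R)-4-{[(E)-but-2-enoyl]oxy}-2-(hydroxymethyl)-6-methyl-7-oxo-6-[(trimethylsilyl)oxy]hept-2-enoate
Product: 11 ethyl (2Z,4R,6R)-2-(bromomethyl)-4-{[(E)-but-2-enoyl]oxy}-6-methyl-7-oxo-6-[(trimethylsilyl)oxy]hept-2-enoate
Conditions: NBS, Me2S, CH2Cl2, −40 to 0 °C
Reagents that add atoms: N-bromosuccinimide, O=C1CCC(=O)N1Br
Why: Corey–Kim-type activation (alkoxysulfonium, then bromide displacement) converts the primary allylic alcohol into the bromide without touching aldehyde, silyl ether or esters; the alkene geometry is unchanged (Z only by CIP).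

Step 7
Reactants: 12 but-2-yne-1,4-diol
Product: 13 4-{[tert-butyl(dimethyl)silyl]oxy}but-2-yn-1-ol
Conditions: NaH (1.0 equiv), TBSCl (1.0 equiv), THF, 0 °C to rt
Reagents that add atoms: tert-butyldimethylsilyl chloride, CC(C)(C)[Si](C)(C)Cl
Why: Monosilylation of a symmetrical diol through its monosodium alkoxide.

Step 8
Reactants: 13 4-{[tert-butyl(dimethyl)silyl]oxy}but-2-yn-1-ol
Product: 14 (Z)-4-{[tert-butyl(dimethyl)silyl]oxy}-3-iodobut-2-en-1-ol
Conditions: Red-Al, THF, 0 °C; then I2, −78 to 0 °C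
Reagents that add atoms: iodine, II
Why: Hydroxyl-directed trans-hydroalumination of the propargylic alcohol puts aluminium on the distal carbon, and iodinolysis with retention gives the vinyl iodide with iodine cis to CH2OH, which fixes the C4=C5 geometry (C3 cis to C6).

Step 9
Reactants: 14 (Z)-4-{[tert-butyl(dimethyl)silyl]oxy}-3-iodobut-2-en-1-ol
Product: 16 (E)-3-({[tert-butyl(dimethyl)silyl]oxy}methyl)pent-2-en-4-yn-1-ol (ethynyl cis to CH2OH), via C-silylated enynol 15 (not isolated)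
Conditions: PdCl2(PPh3)2 (3 mol %), CuI (6 mol %), TMS-acetylene, Et3N, THF, rt; then K2CO3 (cat.), MeOH
Reagents that add atoms: ethynyltrimethylsilane, C#C[Si](C)(C)C
Why: Sonogashira coupling retains the alkene geometry and tolerates the free alcohol; methanolysis then removes the alkynyl silyl group.

Step 10
Reactants: 11 ethyl (2Z,4R,6R)-2-(bromomethyl)-4-{[(E)-but-2-enoyl]oxy}-6-methyl-7-oxo-6-[(trimethylsilyl)oxy]hept-2-enoate; 16 (E)-3-({[tert-butyl(dimethyl)silyl]oxy}methyl)pent-2-en-4-yn-1-ol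
Product: 17 ethyl (2Z,4R,6R,7RS,10E)-2-(bromomethyl)-4-{[(E)-but-2-enoyl]oxy}-10-({[tert-butyl(dimethyl)silyl]oxy}methyl)-7,12-dihydroxy-6-methyl-6-[(trimethylsilyl)oxy]dodeca-2,10-dien-8-ynoate
Conditions: 16 (1.2 equiv), n-BuLi (2.4 equiv), THF, −78 to −20 °C; then 11, −78 °C; AcOH quench
Reagents that add atoms: none
Why: 1,2-Addition of the lithium acetylide (alkoxide–acetylide dianion) to the aldehyde at −78 °C, where acetylides neither alkylate bromides nor attack esters; the C1 carbinol forms as a mixture that is oxidised away next.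

Step 11
Reactants: 17 ethyl (2Z,4R,6R,7RS,10E)-2-(bromomethyl)-4-{[(E)-but-2-enoyl]oxy}-10-({[tert-butyl(dimethyl)silyl]oxy}methyl)-7,12-dihydroxy-6-methyl-6-[(trimethylsilyl)oxy]dodeca-2,10-dien-8-ynoate
Product: 18 ethyl (2Z,4R,6R,10E)-2-(bromomethyl)-4-{[(E)-but-2-enoyl]oxy}-10-({[tert-butyl(dimethyl)silyl]oxy}methyl)-6-methyl-7,12-dioxo-6-[(trimethylsilyl)oxy]dodeca-2,10-dien-8-ynoate
Conditions: Dess–Martin periodinane (3 equiv), CH2Cl2, 0 °C to rt
Reagents that add atoms: none
Why: Dess–Martin oxidation turns the propargylic alcohol into the C1 ynone and the allylic alcohol into the cis-enal (C6) in one operation under non-basic conditions that spare the allylic bromide.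

Step 12
Reactants: 18 ethyl (2Z,4R,6R,10E)-2-(bromomethyl)-4-{[(E)-but-2-enoyl]oxy}-10-({[tert-butyl(dimethyl)silyl]oxy}methyl)-6-methyl-7,12-dioxo-6-[(trimethylsilyl)oxy]dodeca-2,10-dien-8-ynoate
Product: 21 (6S,7S,8R,10R)-8-[(E)-but-2-enoyloxy]-15-[tert-butyl(dimethyl)silyloxy]-10-hydroxy-1-oxogermacra-4,11(13)-dien-2-yn-12,6-olide (C3 and C6 cis on C4=C5), via macrocyclic hydroxy ester 19 (not isolated), via silylated macrolactone 20 (not isolated)
Conditions: CrCl2 (6 equiv), THF/DMF, 18 added over 10 h (2 mM), rt; then citric acid, MeOH, rt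
Reagents that add atoms: none
Why: Intramolecular Nozaki–Hiyama/Barbier allylation: the allylchromium from the 2-(bromomethyl)enoate adds through C7 to the C6 aldehyde in a chair transition state with both ring chains equatorial (6,7-trans lactone) and with C8–H eclipsing the allyl unit so that the tethered aldehyde arrives from the C9 face (7,8 relationship of the target); the C6 alkoxide then lactonises onto C12 and mild acid removes the tertiary TMS ether.

Step 13
Reactants: 21 (6S,7S,8R,10R)-8-[(E)-but-2-enoyloxy]-15-[tert-butyl(dimethyl)silyloxy]-10-hydroxy-1-oxogermacra-4,11(13)-dien-2-yn-12,6-olide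
Product: 23 CNP0225232.1, (4Z,6S,7S,8R,10R)-8-[(E)-but-2-enoyloxy]-15-hydroxy-1-oxo-3,10-epoxygermacra-2,4,11(13)-trien-12,6-olide, via 15-O-TBS furanone 22 (not isolated)
Conditions: Ph3PAuNTf2 (5 mol %), CH2Cl2, rt; then HF·pyridine, THF, 0 °C
Reagents that add atoms: none
Why: Gold(I) activation of the strained ynone triggers 5-endo-dig attack of C10–OH on C3 (cycloisomerisation of an α′-hydroxy ynone to a 3(2H)-furanone, the C10–O–C3 bridge of the proposed biogenesis) without touching C10, and HF·pyridine then cleaves the primary TBS ether.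

**Compound list**
1 | (R)-(−)-linalool | C=C[C@](C)(O)CCC=C(C)C | starting material
2 | (3R)-3,7-dimethyl-3-[(trimethylsilyl)oxy]octa-1,6-diene | C=C[C@](C)(O[Si](C)(C)C)CCC=C(C)C | intermediate
3 | (2R)-2-methyl-2-[(trimethylsilyl)oxy]pentanedial | O=C[C@](C)(O[Si](C)(C)C)CCC=O | intermediate
4 | (E)-but-2-enoyl chloride | C/C=C/C(=O)Cl | starting material
5 | (E)-but-2-eneperoxoic acid (peroxycrotonic acid, present as its sodium salt in the flask) | C/C=C/C(=O)OO | intermediate
6 | bis[(E)-but-2-enoyl] peroxide | C/C=C/C(=O)OOC(=O)/C=C/C | intermediate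
7 | triethyl phosphonoacetate | CCOC(=O)CP(=O)(OCC)OCC | starting material
8 | ethyl 2-(diethoxyphosphoryl)-3-hydroxypropanoate (racemic) | CCOC(=O)C(CO)P(=O)(OCC)OCC | intermediate
9 | (2R,4R)-4-methyl-1,5-dioxo-4-[(trimethylsilyl)oxy]pentan-2-yl (E)-but-2-enoate | O=C[C@H](OC(=O)/C=C/C)C[C@@](C)(O[Si](C)(C)C)C=O | intermediate
10 | ethyl (2E,4R,6R)-4-{[(E)-but-2-enoyl]oxy}-2-(hydroxymethyl)-6-methyl-7-oxo-6-[(trimethylsilyl)oxy]hept-2-enoate | CCOC(=O)/C(CO)=C/[C@H](OC(=O)/C=C/C)C[C@@](C)(O[Si](C)(C)C)C=O | intermediate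
11 | ethyl (2Z,4R,6R)-2-(bromomethyl)-4-{[(E)-but-2-enoyl]oxy}-6-methyl-7-oxo-6-[(trimethylsilyl)oxy]hept-2-enoate | CCOC(=O)/C(CBr)=C/[C@H](OC(=O)/C=C/C)C[C@@](C)(O[Si](C)(C)C)C=O | intermediate
12 | but-2-yne-1,4-diol | OCC#CCO | starting material
13 | 4-{[tert-butyl(dimethyl)silyl]oxy}but-2-yn-1-ol | OCC#CCO[Si](C)(C)C(C)(C)C | intermediate
14 | (Z)-4-{[tert-butyl(dimethyl)silyl]oxy}-3-iodobut-2-en-1-ol | OC/C=C(\I)CO[Si](C)(C)C(C)(C)C | intermediate
15 | (E)-3-({[tert-butyl(dimethyl)silyl]oxy}methyl)-5-(trimethylsilyl)pent-2-en-4-yn-1-ol | OC/C=C(\C#C[Si](C)(C)C)CO[Si](C)(C)C(C)(C)C | intermediate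
16 | (E)-3-({[tert-butyl(dimethyl)silyl]oxy}methyl)pent-2-en-4-yn-1-ol | OC/C=C(\C#C)CO[Si](C)(C)C(C)(C)C | intermediate
17 | ethyl (2Z,4R,6R,7RS,10E)-2-(bromomethyl)-4-{[(E)-but-2-enoyl]oxy}-10-({[tert-butyl(dimethyl)silyl]oxy}methyl)-7,12-dihydroxy-6-methyl-6-[(trimethylsilyl)oxy]dodeca-2,10-dien-8-ynoate | CCOC(=O)/C(CBr)=C/[C@H](OC(=O)/C=C/C)C[C@@](C)(O[Si](C)(C)C)C(O)C#C/C(CO[Si](C)(C)C(C)(C)C)=C\CO | intermediate
18 | ethyl (2Z,4R,6R,10E)-2-(bromomethyl)-4-{[(E)-but-2-enoyl]oxy}-10-({[tert-butyl(dimethyl)silyl]oxy}methyl)-6-methyl-7,12-dioxo-6-[(trimethylsilyl)oxy]dodeca-2,10-dien-8-ynoate | CCOC(=O)/C(CBr)=C/[C@H](OC(=O)/C=C/C)C[C@@](C)(O[Si](C)(C)C)C(=O)C#C/C(CO[Si](C)(C)C(C)(C)C)=C\C=O | intermediate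
19 | ring-closed hydroxy ester: ethyl 8-[(E)-but-2-enoyloxy]-15-[tert-butyl(dimethyl)silyloxy]-6-hydroxy-1-oxo-10-(trimethylsilyloxy)germacra-4,11(13)-dien-2-yn-12-oate, same spatial arrangement as 20 | CCOC(=O)C(=C)[C@@H]1[C@@H](O)/C=C(/CO[Si](C)(C)C(C)(C)C)C#CC(=O)[C@](C)(O[Si](C)(C)C)C[C@H]1OC(=O)/C=C/C | intermediate
20 | (6S,7S,8R,10R)-8-[(E)-but-2-enoyloxy]-15-[tert-butyl(dimethyl)silyloxy]-1-oxo-10-(trimethylsilyloxy)germacra-4,11(13)-dien-2-yn-12,6-olide | C=C1C(=O)O[C@H]2/C=C(/CO[Si](C)(C)C(C)(C)C)C#CC(=O)[C@](C)(O[Si](C)(C)C)C[C@@H](OC(=O)/C=C/C)[C@H]12 | intermediate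
21 | (6S,7S,8R,10R)-8-[(E)-but-2-enoyloxy]-15-[tert-butyl(dimethyl)silyloxy]-10-hydroxy-1-oxogermacra-4,11(13)-dien-2-yn-12,6-olide | C=C1C(=O)O[C@H]2/C=C(/CO[Si](C)(C)C(C)(C)C)C#CC(=O)[C@](C)(O)C[C@@H](OC(=O)/C=C/C)[C@H]12 | intermediate
22 | 15-O-[tert-butyl(dimethyl)silyl] ether of 23 | C=C1C(=O)O[C@H]2/C=C(/CO[Si](C)(C)C(C)(C)C)C3=CC(=O)[C@@](C)(C[C@@H](OC(=O)/C=C/C)[C@H]12)O3 | intermediate
23 | CNP0225232.1, (4Z,6S,7S,8R,10R)-8-[(E)-but-2-enoyloxy]-15-hydroxy-1-oxo-3,10-epoxygermacra-2,4,11(13)-trien-12,6-olide | C=C1C(=O)O[C@H]2/C=C(/CO)C3=CC(=O)[C@@](C)(C[C@@H](OC(=O)/C=C/C)[C@H]12)O3 | target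

**Count**
Total step count: 13 (including the two reagent preparations, steps 3 and 4).
Longest linear sequence: 8 (steps 1, 2, 5, 6, 10, 11, 12, 13).

**Three steps most likely to fail**

Step 12 (macrocyclisation). The ring being closed holds an alkyne and a cis-alkene. C6 and C7 are set only by the transition-state preferences argued above. The allylchromium also has the C8 crotonate in a position from which reductive 1,4-elimination to a diene could compete with a slow ring closure. The fallback sets out from 18 and comes back at 22, and reverses the order of the last two rings. Citric acid in MeOH frees the tertiary alcohol to give the acyclic hydroxy-ynone F1. Ph3PAuNTf2 closes this to the acyclic furanone enal bromide F2. The CrCl2 allylation is then run on F2: the C2–C3 unit is no longer a linear alkyne inside the forming ring, so closure is less strained and faster relative to elimination. Lactonisation gives 22, which the HF·pyridine stage of step 13 turns into 23.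

Step 5 (α-acyloxylation/olefination). The peroxide 6 is untested in this role: the enamine could add in a Michael sense to the crotonoyl unit, and the α-acyloxy aldehyde could epimerise before olefination. The fallback sets out from 2 and comes back at 11. One equivalent of ozone cleaves only the trisubstituted alkene of 2 to give the mono-aldehyde F3. L-Proline/nitrosobenzene α-aminoxylation (known sense: (R)) with olefination by 8 in the same flask gives the anilinooxy ester F4. Zn/NH4Cl cleaves the N–O bond to the diol F5. NBS/Me2S brominates only the primary allylic alcohol to give the bromo alcohol F6. Crotonic anhydride with catalytic Sc(OTf)3 acylates the secondary alcohol to give the vinyl crotonate F7. OsO4 (cat.)/NaIO4/2,6-lutidine cleaves the vinyl group to give 11.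

Step 10 (acetylide addition beside an allylic bromide). The acetylide or the alkoxide could attack the 2-(bromomethyl)enoate in an SN2′ sense. The fallback sets out from 10 (with 14 as partner) and comes back at 18, so the bromide never meets a carbanion. Ethynylmagnesium bromide adds to the aldehyde of 10 to give the terminal alkyne diol F8. MnO2 oxidises 14 to the iodo-enal F9. Sonogashira coupling of F8 with F9 gives the enyne aldehyde diol F10. NBS/Me2S converts its only primary allylic alcohol into the bromide F11. Dess–Martin oxidation of the remaining propargylic alcohol gives 18.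

**Further compounds**
F1 | step 12 | ethyl (2Z,4R,6R,10E)-2-(bromomethyl)-4-{[(E)-but-2-enoyl]oxy}-10-({[tert-butyl(dimethyl)silyl]oxy}methyl)-6-hydroxy-6-methyl-7,12-dioxododeca-2,10-dien-8-ynoate | CCOC(=O)/C(CBr)=C/[C@H](OC(=O)/C=C/C)C[C@@](C)(O)C(=O)C#C/C(CO[Si](C)(C)C(C)(C)C)=C\C=O
F2 | step 12 | ethyl (2Z,4R)-2-(bromomethyl)-4-{[(E)-but-2-enoyl]oxy}-5-[(2R)-2-methyl-3-oxo-5-(cis-1-{[tert-butyl(dimethyl)silyl]oxy}-4-oxobut-2-en-2-yl)-2,3-dihydrofuran-2-yl]pent-2-enoate (furanone ring cis to CHO) | CCOC(=O)/C(CBr)=C/[C@H](OC(=O)/C=C/C)C[C@@]1(C)OC(/C(CO[Si](C)(C)C(C)(C)C)=C\C=O)=CC1=O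
F3 | step 5 | (4R)-4-methyl-4-[(trimethylsilyl)oxy]hex-5-enal | C=C[C@](C)(O[Si](C)(C)C)CCC=O
F4 | step 5 | ethyl (2E,4R,6R)-4-(anilinooxy)-2-(hydroxymethyl)-6-methyl-6-[(trimethylsilyl)oxy]octa-2,7-dienoate | CCOC(=O)/C(CO)=C/[C@H](ONc1ccccc1)C[C@@](C)(O[Si](C)(C)C)C=C
F5 | step 5 | ethyl (2E,4R,6R)-4-hydroxy-2-(hydroxymethyl)-6-methyl-6-[(trimethylsilyl)oxy]octa-2,7-dienoate | CCOC(=O)/C(CO)=C/[C@H](O)C[C@@](C)(O[Si](C)(C)C)C=C
F6 | step 5 | ethyl (2Z,4R,6R)-2-(bromomethyl)-4-hydroxy-6-methyl-6-[(trimethylsilyl)oxy]octa-2,7-dienoate | CCOC(=O)/C(CBr)=C/[C@H](O)C[C@@](C)(O[Si](C)(C)C)C=C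
F7 | step 5 | ethyl (2Z,4R,6R)-2-(bromomethyl)-4-{[(E)-but-2-enoyl]oxy}-6-methyl-6-[(trimethylsilyl)oxy]octa-2,7-dienoate | CCOC(=O)/C(CBr)=C/[C@H](OC(=O)/C=C/C)C[C@@](C)(O[Si](C)(C)C)C=C
F8 | step 10 | ethyl (2E,4R,6R,7RS)-4-{[(E)-but-2-enoyl]oxy}-7-hydroxy-2-(hydroxymethyl)-6-methyl-6-[(trimethylsilyl)oxy]non-2-en-8-ynoate | CCOC(=O)/C(CO)=C/[C@H](OC(=O)/C=C/C)C[C@@](C)(O[Si](C)(C)C)C(O)C#C
F9 | step 10 | (Z)-4-{[tert-butyl(dimethyl)silyl]oxy}-3-iodobut-2-enal | O=C/C=C(\I)CO[Si](C)(C)C(C)(C)C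
F10 | step 10 | ethyl (2E,4R,6R,7RS,10E)-4-{[(E)-but-2-enoyl]oxy}-10-({[tert-butyl(dimethyl)silyl]oxy}methyl)-7-hydroxy-2-(hydroxymethyl)-6-methyl-12-oxo-6-[(trimethylsilyl)oxy]dodeca-2,10-dien-8-ynoate | CCOC(=O)/C(CO)=C/[C@H](OC(=O)/C=C/C)C[C@@](C)(O[Si](C)(C)C)C(O)C#C/C(CO[Si](C)(C)C(C)(C)C)=C\C=O
F11 | step 10 | ethyl (2Z,4R,6R,7RS,10E)-2-(bromomethyl)-4-{[(E)-but-2-enoyl]oxy}-10-({[tert-butyl(dimethyl)silyl]oxy}methyl)-7-hydroxy-6-methyl-12-oxo-6-[(trimethylsilyl)oxy]dodeca-2,10-dien-8-ynoate | CCOC(=O)/C(CBr)=C/[C@H](OC(=O)/C=C/C)C[C@@](C)(O[Si](C)(C)C)C(O)C#C/C(CO[Si](C)(C)C(C)(C)C)=C\C=O
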